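**Plan**

1. Retrosynthetic cuts: the enal CHO back to its allylic CH2OH; the 3-hydroxypropyl arm back to a CH2–CO2R arm plus one CH2; the ring bond C2–C3 (quaternary carbon to CH) by a radical closure; the bond C3–C4 by a Suzuki coupling; the bonds C2–homofarnesyl, C1–CH3 and (alkylidene C)–CH3 by two carbomagnesiations of octa-2,6-diyne-1,8-diol, whose eight carbons become HOCH2–C2–C1–C6–C5–C4–C(=)–CHO.
2. Enabling feature: the quaternary C2 carries a CH2OH and lies between the C1 carbinol and the C3 methine, so an oxirane spanning C2 and that CH2 is a masked tertiary C2 radical that leaves its own hydroxymethyl group on opening. C3 is the β-carbon of an acrylate hung on the alkylidene carbon C4, and the tether C1–C6–C5–C4 makes the attack 6-exo while the fully substituted C4=C alkene stays outside the radical chain.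
3. Forward order: diyne diol; end one: carbomagnesiation (homofarnesyl, then CH3), Sharpless epoxidation, transposition to the tertiary allylic alcohol; end two: carbomagnesiation/iodination, directed epoxidation, Suzuki coupling; then the only ring is closed (C2–C3), the arm is homologated and the enal is unveiled last.
4. Stereochemistry: C1 from the Sharpless epoxidation (catalyst control); C2 and C3 relayed from C1 in the ring closure; the (Z) enal geometry from anti-carbomagnesiation/iodination and a stereoretentive coupling; the two (E) chain alkenes from farnesyl bromide.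

Key step: step 14

Remark: homofarnesyl = (3E,7E)-4,8,12-trimethyltrideca-3,7,11-trien-1-yl; TBS = tert-butyldimethylsilyl; Piv = 2,2-dimethylpropanoyl. Ring locants: C1 = carbinol carbon (CH3, OH), C2 = quaternary carbon, C3 = CH, C4 = alkylidene carbon, C5 and C6 = CH2. The oxirane carbon of 21 and 23 becomes a planar radical in step 14, so it is carried as an epimer mixture. Compound 8 is used as paraformaldehyde; step 4 takes up two CH2O units of it, one entered as reactant 8 and the second on the reagent line of that step.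

**Route**

Step 1
Reactants: 1 (2E,6E)-farnesyl bromide; 2 (chloromethyl)(isopropoxy)dimethylsilane
Product: 4 isopropoxydimethyl(homofarnesyl)silane, via silylmethyl Grignard reagent 3 (not isolated)
Conditions: 2, Mg, THF, rt; then 1, Li2CuCl4 (3 mol %), THF, −20 → 0 °C
Reagents that add atoms: none
Why: Copper-catalysed Grignard cross-coupling (Kumada type) of the silylmethyl Grignard reagent, a hydroxymethyl anion equivalent, should displace the primary allylic bromide at its α-carbon, adding one carbon and keeping both E alkenes.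

Step 2
Reactants: 4 isopropoxydimethyl(homofarnesyl)silane
Product: 5 (3E,7E)-homofarnesol
Conditions: H2O2 (30 %), KF, KHCO3, THF/MeOH, rt
Reagents that add atoms: hydrogen peroxide, OO
Why: Fleming–Tamao oxidation should convert the alkoxysilyl C–Si bond into C–OH without touching the trisubstituted alkenes.

Step 3
Reactants: 5 (3E,7E)-homofarnesol
Product: 6 (3E,7E)-homofarnesyl bromide
Conditions: CBr4, PPh3, CH2Cl2, 0 °C
Reagents that add atoms: tetrabromomethane, BrC(Br)(Br)Br
Why: Appel bromination of a primary alcohol under neutral conditions.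

Step 4
Reactants: 7 hexa-1,5-diyne; 8 paraformaldehyde
Product: 9 octa-2,6-diyne-1,8-diol
Conditions: n-BuLi (2.2 equiv), THF, −78 °C; (CH2O)n (3 equiv of CH2O), −78 °C → rt; then H2O
Reagents that add atoms: formaldehyde as the second CH2O unit of paraformaldehyde, C=O
Why: Double deprotonation of the two terminal alkynes gives the dilithium bis-acetylide, and each acetylide adds to one molecule of formaldehyde (alkynylation of an aldehyde), so two CH2O units are taken up per diyne.

Step 5
Reactants: 9 octa-2,6-diyne-1,8-diol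
Product: 10 8-[(tert-butyldimethylsilyl)oxy]octa-2,6-diyn-1-ol
Conditions: NaH (1.0 equiv), THF, 0 °C; TBSCl (1.0 equiv), rt
Reagents that add atoms: tert-butyldimethylsilyl chloride, CC(C)(C)[Si](C)(C)Cl
Why: Monosilylation of a symmetrical diol through its sparingly soluble monosodium alkoxide should leave one propargylic OH free to direct the next step.

Step 6
Reactants: 10 8-[(tert-butyldimethylsilyl)oxy]octa-2,6-diyn-1-ol; 6 (3E,7E)-homofarnesyl bromide
Product: 13 (2E)-8-(TBSO)-3-methyl-2-(homofarnesyl)oct-2-en-6-yn-1-ol, via homofarnesylmagnesium bromide 11 (not isolated), via alkenylmagnesium chelate 12 (not isolated)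
Conditions: 10, EtMgBr (1.0 equiv), THF, 0 °C; 11 (from 6, Mg, THF; 1.6 equiv), CuI (15 mol %), −20 °C → rt; then MeI, DMPU, 0 °C → rt; H2O
Reagents that add atoms: iodomethane, CI
Why: Alkoxide-directed, copper-catalysed anti-carbomagnesiation of the propargylic alcohol should place homofarnesyl on the carbon next to CH2OH and magnesium, held cis to CH2OH in a five-membered chelate, on the other carbon, where copper-assisted methylation with retention gives the single (E) tetrasubstituted allylic alcohol.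

Step 7
Reactants: 13 (2E)-8-(TBSO)-3-methyl-2-(homofarnesyl)oct-2-en-6-yn-1-ol
Product: 14 [(2R,3R)-3-methyl-3-[5-(TBSO)pent-3-yn-1-yl]-2-(homofarnesyl)oxiran-2-yl]methanol
Conditions: Ti(OiPr)4 (10 mol %), D-(−)-diethyl tartrate (14 mol %), t-BuOOH (2 equiv), 4 Å molecular sieves, CH2Cl2, −25 °C
Reagents that add atoms: tert-butyl hydroperoxide, CC(C)(C)OO
Why: Sharpless asymmetric epoxidation, in which the D-(−)-tartrate (the opposite sense to the L-(+)-tartrate epoxidation of geraniol, which has the same substitution pattern) should make the methyl-bearing oxirane carbon, the future C1, R by catalyst control.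

Step 8
Reactants: 14 [(2R,3R)-3-methyl-3-[5-(TBSO)pent-3-yn-1-yl]-2-(homofarnesyl)oxiran-2-yl]methanol
Product: 16 (3R)-8-(TBSO)-3-methyl-2-(homofarnesyl)oct-1-en-6-yn-3-ol, via epoxy iodide 15 (not isolated)
Conditions: PPh3, I2, imidazole, Et2O/MeCN, 0 °C; filter, concentrate; then Zn dust, AcOH (2 equiv), EtOH, rt
Reagents that add atoms: none
Why: Appel-type iodination followed by zinc-induced reductive β-elimination (the 2,3-epoxy alcohol to tertiary allylic alcohol transposition) should open the oxirane without breaking the C1–O bond, so the C1 configuration is kept.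

Step 9
Reactants: 16 (3R)-8-(TBSO)-3-methyl-2-(homofarnesyl)oct-1-en-6-yn-3-ol
Product: 17 (3R)-3-methyl-2-(homofarnesyl)oct-1-en-6-yne-3,8-diol
Conditions: Bu4NF (1.2 equiv), THF, 0 °C → rt
Reagents that add atoms: none
Why: Fluoride cleavage of the silyl ether frees the second propargylic alcohol.

Step 10
Reactants: 17 (3R)-3-methyl-2-(homofarnesyl)oct-1-en-6-yne-3,8-diol
Product: 19 (3R,6Z)-6-iodo-3,7-dimethyl-2-(homofarnesyl)octa-1,6-diene-3,8-diol, via alkenylmagnesium chelate 18 (not isolated)
Conditions: MeMgBr (5 equiv), CuI (20 mol %), THF, −20 °C → rt; then I2, −78 → 0 °C; aq. Na2S2O3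
Reagents that add atoms: methylmagnesium bromide, C[Mg]Br; iodine, II
Why: A second alkoxide-directed anti-carbomagnesiation, now with CH3 transfer and iodinolysis with retention, should give the (Z)-iodoalkene with iodine cis to CH2OH and the tether cis to CH3, which is the geometry of the target enal.

Step 11
Reactants: 19 (3R,6Z)-6-iodo-3,7-dimethyl-2-(homofarnesyl)octa-1,6-diene-3,8-diol
Product: 20 (2Z,6R)-6-hydroxy-3-iodo-2,6-dimethyl-7-(homofarnesyl)octa-2,7-dien-1-yl pivalate
Conditions: PivCl (1.1 equiv), pyridine, DMAP (5 mol %), CH2Cl2, 0 °C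
Reagents that add atoms: pivaloyl chloride, CC(C)(C)C(=O)Cl
Why: Selective acylation of the primary allylic alcohol beside the tertiary one masks the only other allylic OH before the directed epoxidation and blocks a later oxa-Michael addition.

Step 12
Reactants: 20 (2Z,6R)-6-hydroxy-3-iodo-2,6-dimethyl-7-(homofarnesyl)octa-2,7-dien-1-yl pivalate
Product: 21 (2Z,6R)-6-hydroxy-3-iodo-2-methyl-6-[2-(homofarnesyl)oxiran-2-yl]hept-2-en-1-yl pivalate
Conditions: VO(acac)2 (5 mol %), t-BuOOH (1.5 equiv), CH2Cl2, 0 °C → rt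
Reagents that add atoms: tert-butyl hydroperoxide, CC(C)(C)OO
Why: Hydroxyl-directed vanadium-catalysed epoxidation should touch only the 1,1-disubstituted alkene of the free tertiary allylic alcohol, and removing this alkene before the palladium step avoids a competing 5-exo Heck closure.

Step 13
Reactants: 21 (2Z,6R)-6-hydroxy-3-iodo-2-methyl-6-[2-(homofarnesyl)oxiran-2-yl]hept-2-en-1-yl pivalate; 22 ethyl (2E)-3-(4,4,5,5-tetramethyl-1,3,2-dioxaborolan-2-yl)prop-2-enoate
Product: 23 ethyl (2E,4Z)-4-{(3R)-3-hydroxy-3-[2-(homofarnesyl)oxiran-2-yl]butyl}-5-methyl-6-(pivaloyloxy)hexa-2,4-dienoate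
Conditions: PdCl2(dppf) (5 mol %), K3PO4 (3 equiv), THF/H2O (10:1), 45 °C
Reagents that add atoms: none
Why: Suzuki–Miyaura coupling of the iodoalkene with the (E)-alkenylboronate proceeds with retention at both partners and should give the (2E,4Z)-dienoate.

Step 14
Reactants: 23 ethyl (2E,4Z)-4-{(3R)-3-hydroxy-3-[2-(homofarnesyl)oxiran-2-yl]butyl}-5-methyl-6-(pivaloyloxy)hexa-2,4-dienoate
Product: 25 cis-fused δ-lactone of 24 (C2 CH2O acylated by the C3 acetic arm), via hydroxy ester 24 (not isolated)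
Conditions: Cp2TiCl2 (20 mol %), Mn dust (2 equiv), 2,4,6-collidine·HCl (2.5 equiv), THF (0.02 M), rt; then PPTS (cat.), PhMe, 50 °C
Reagents that add atoms: none
Why: Cp2TiCl (trivalent titanium, regenerated by Mn and turned over by collidinium chloride) transfers one electron to the oxirane, which opens at its fully substituted carbon to a tertiary β-titanoxy radical; this adds to the β-carbon of the dienoate, and the resulting α-ester radical is reduced to a titanium enolate and protonated, after which the hydroxy ester lactonises under acid. The closest known reaction type is the reductive epoxide–acrylate cyclisation with the Nugent–RajanBabu reagent in its catalytic form. The cyclohexane closes in the 6-exo-trig mode; the competing 5-exo and 6-endo closures would have to attack the fully substituted carbons of the tetrasubstituted alkene and should be suppressed, and that alkene, lying outside the radical chain, keeps its geometry. The methine centre C3 is set in a chair transition state in which A(1,3) strain with the cis CH2OPiv group holds the acrylate arm axial, and the C1 carbinol centre then places its smaller OH, not its CH3, in the syn-axial position, so arm and OH end up cis. The quaternary centre C2 is set by the same C1 centre, because the titanium alkoxide on the CH2O group can bind the C1 hydroxyl and the ester carbonyl only from the equatorial position gauche to both, which puts CH2O cis to OH and the homofarnesyl chain axial. The step needs the radical to outlive capture by a second titanium centre, which its tertiary, hindered nature and the low stationary titanium concentration of the catalytic protocol should secure.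

Step 15
Reactants: 25 cis-fused δ-lactone
Product: 26 lactol of 25 with the pivalate removed
Conditions: iBu2AlH (6 equiv), CH2Cl2, −78 °C; aq. potassium sodium tartrate
Reagents that add atoms: none
Why: At −78 °C iBu2AlH should reduce the δ-lactone only to the lactol (stable aluminium hemiacetal) and cleave the pivalate reductively.

Step 16
Reactants: 26 lactol
Product: 27 (1R,2R,3S,4Z)-3-allyl-2-(hydroxymethyl)-4-(1-hydroxypropan-2-ylidene)-1-methyl-2-(homofarnesyl)cyclohexan-1-ol
Conditions: Ph3PCH3Br (6 equiv), KOtBu (5.5 equiv), THF, 0 °C → rt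
Reagents that add atoms: methyltriphenylphosphonium bromide, C[P+](c1ccccc1)(c1ccccc1)c1ccccc1.[Br-]
Why: Wittig methylenation of the open hydroxy-aldehyde form of the lactol should give the allyl arm and free the CH2OH on C2.

Step 17
Reactants: 27 (1R,2R,3S,4Z)-3-allyl-2-(hydroxymethyl)-4-(1-hydroxypropan-2-ylidene)-1-methyl-2-(homofarnesyl)cyclohexan-1-ol
Product: 29 (1R,2R,3S,4Z)-2-(hydroxymethyl)-4-(1-hydroxypropan-2-ylidene)-3-(3-hydroxypropyl)-1-methyl-2-(homofarnesyl)cyclohexan-1-ol, via alkylborane 28 (not isolated)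
Conditions: 9-BBN (5 equiv), THF, 0 °C → rt; then NaOH (3 M), H2O2 (30 %), 0 °C
Reagents that add atoms: hydrogen peroxide, OO
Why: Hydroboration–oxidation with 9-BBN is selective for the monosubstituted terminal alkene over the tri- and tetrasubstituted ones and should give the primary alcohol (anti-Markovnikov).

Step 18
Reactants: 29 (1R,2R,3S,4Z)-2-(hydroxymethyl)-4-(1-hydroxypropan-2-ylidene)-3-(3-hydroxypropyl)-1-methyl-2-(homofarnesyl)cyclohexan-1-ol
Product: 30 target CNP0284886.2
Conditions: MnO2 (20 equiv), CH2Cl2, rt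
Reagents that add atoms: none
Why: MnO2 should oxidise only the allylic primary alcohol, leaving the two saturated primary alcohols, the tertiary alcohol and the alkene geometry untouched.

**Compound list**

1 | (2E,6E)-farnesyl bromide, (2E,6E)-1-bromo-3,7,11-trimethyldodeca-2,6,10-triene | CC(C)=CCC/C(C)=C/CC/C(C)=C/CBr | starting material
2 | (chloromethyl)(isopropoxy)dimethylsilane | CC(C)O[Si](C)(C)CCl | starting material
3 | [(isopropoxydimethylsilyl)methyl]magnesium chloride | CC(C)O[Si](C)(C)C[Mg]Cl | intermediate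
4 | isopropoxydimethyl[(3E,7E)-4,8,12-trimethyltrideca-3,7,11-trien-1-yl]silane | CC(C)=CCC/C(C)=C/CC/C(C)=C/CC[Si](C)(C)OC(C)C | intermediate
5 | (3E,7E)-4,8,12-trimethyltrideca-3,7,11-trien-1-ol (homofarnesol) | CC(C)=CCC/C(C)=C/CC/C(C)=C/CCO | intermediate
6 | (3E,7E)-1-bromo-4,8,12-trimethyltrideca-3,7,11-triene (homofarnesyl bromide) | CC(C)=CCC/C(C)=C/CC/C(C)=C/CCBr | intermediate
7 | hexa-1,5-diyne | C#CCCC#C | starting material
8 | paraformaldehyde (formaldehyde unit) | C=O | starting material
9 | octa-2,6-diyne-1,8-diol | OCC#CCCC#CCO | intermediate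
10 | 8-[(tert-butyldimethylsilyl)oxy]octa-2,6-diyn-1-ol | OCC#CCCC#CCO[Si](C)(C)C(C)(C)C | intermediate
11 | homofarnesylmagnesium bromide | CC(C)=CCC/C(C)=C/CC/C(C)=C/CC[Mg]Br | intermediate
12 | bromomagnesium alkoxide of (2Z)-3-(bromomagnesio)-8-(TBSO)-2-(homofarnesyl)oct-2-en-6-yn-1-ol (Mg cis to CH2O) | Br[Mg]OC/C(CC/C=C(\C)CC/C=C(\C)CCC=C(C)C)=C(\[Mg]Br)CCC#CCO[Si](C)(C)C(C)(C)C | intermediate
13 | (2E)-8-(TBSO)-3-methyl-2-(homofarnesyl)oct-2-en-6-yn-1-ol | OC/C(CC/C=C(\C)CC/C=C(\C)CCC=C(C)C)=C(\C)CCC#CCO[Si](C)(C)C(C)(C)C | intermediate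
14 | [(2R,3R)-3-methyl-3-[5-(TBSO)pent-3-yn-1-yl]-2-(homofarnesyl)oxiran-2-yl]methanol | OC[C@@]1(CC/C=C(\C)CC/C=C(\C)CCC=C(C)C)O[C@]1(C)CCC#CCO[Si](C)(C)C(C)(C)C | intermediate
15 | (2S,3R)-2-(iodomethyl)-3-methyl-3-[5-(TBSO)pent-3-yn-1-yl]-2-(homofarnesyl)oxirane | IC[C@@]1(CC/C=C(\C)CC/C=C(\C)CCC=C(C)C)O[C@]1(C)CCC#CCO[Si](C)(C)C(C)(C)C | intermediate
16 | (3R)-8-(TBSO)-3-methyl-2-(homofarnesyl)oct-1-en-6-yn-3-ol | C=C(CC/C=C(\C)CC/C=C(\C)CCC=C(C)C)[C@](C)(O)CCC#CCO[Si](C)(C)C(C)(C)C | intermediate
17 | (3R)-3-methyl-2-(homofarnesyl)oct-1-en-6-yne-3,8-diol | C=C(CC/C=C(\C)CC/C=C(\C)CCC=C(C)C)[C@](C)(O)CCC#CCO | intermediate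
18 | bis(bromomagnesium) alkoxide of (3R,6Z)-6-(bromomagnesio)-3,7-dimethyl-2-(homofarnesyl)octa-1,6-diene-3,8-diol (Mg cis to CH2O) | C=C(CC/C=C(\C)CC/C=C(\C)CCC=C(C)C)[C@](C)(O[Mg]Br)CC/C([Mg]Br)=C(\C)CO[Mg]Br | intermediate
19 | (3R,6Z)-6-iodo-3,7-dimethyl-2-(homofarnesyl)octa-1,6-diene-3,8-diol | C=C(CC/C=C(\C)CC/C=C(\C)CCC=C(C)C)[C@](C)(O)CC/C(I)=C(\C)CO | intermediate
20 | (2Z,6R)-6-hydroxy-3-iodo-2,6-dimethyl-7-(homofarnesyl)octa-2,7-dien-1-yl 2,2-dimethylpropanoate | C=C(CC/C=C(\C)CC/C=C(\C)CCC=C(C)C)[C@](C)(O)CC/C(I)=C(\C)COC(=O)C(C)(C)C | intermediate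
21 | (2Z,6R)-6-hydroxy-3-iodo-2-methyl-6-[2-(homofarnesyl)oxiran-2-yl]hept-2-en-1-yl 2,2-dimethylpropanoate (both oxirane epimers) | C1OC1(CC/C=C(\C)CC/C=C(\C)CCC=C(C)C)[C@](C)(O)CC/C(I)=C(\C)COC(=O)C(C)(C)C | intermediate
22 | ethyl (2E)-3-(4,4,5,5-tetramethyl-1,3,2-dioxaborolan-2-yl)prop-2-enoate | CCOC(=O)/C=C/B1OC(C)(C)C(C)(C)O1 | starting material
23 | ethyl (2E,4Z)-4-{(3R)-3-hydroxy-3-[2-(homofarnesyl)oxiran-2-yl]butyl}-5-methyl-6-(pivaloyloxy)hexa-2,4-dienoate (both oxirane epimers) | C1OC1(CC/C=C(\C)CC/C=C(\C)CCC=C(C)C)[C@](C)(O)CC/C(=C(\C)COC(=O)C(C)(C)C)/C=C/C(=O)OCC | intermediate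
24 | (1R,2R,3S,4Z)-3-(2-ethoxy-2-oxoethyl)-2-(hydroxymethyl)-1-methyl-4-[1-(pivaloyloxy)propan-2-ylidene]-2-(homofarnesyl)cyclohexan-1-ol | CC(C)=CCC/C(C)=C/CC/C(C)=C/CC[C@]1(CO)[C@@H](CC(=O)OCC)/C(=C(/C)COC(=O)C(C)(C)C)CC[C@@]1(C)O | intermediate
25 | cis-fused δ-lactone of 24 (3-oxabicyclo[4.4.0]decan-4-one; C2 CH2–O acylated by the C3 acetic arm; ring centres and alkene as in 24) | CC(C)=CCC/C(C)=C/CC/C(C)=C/CC[C@@]13COC(=O)C[C@H]3/C(=C(/C)COC(=O)C(C)(C)C)CC[C@@]1(C)O | intermediate
26 | lactol of 25 with free allylic CH2OH (anomeric mixture) | CC(C)=CCC/C(C)=C/CC/C(C)=C/CC[C@@]13COC(O)C[C@H]3/C(=C(/C)CO)CC[C@@]1(C)O | intermediate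
27 | (1R,2R,3S,4Z)-3-allyl-2-(hydroxymethyl)-4-(1-hydroxypropan-2-ylidene)-1-methyl-2-(homofarnesyl)cyclohexan-1-ol | CC(C)=CCC/C(C)=C/CC/C(C)=C/CC[C@]1(CO)[C@@H](CC=C)/C(=C(/C)CO)CC[C@@]1(C)O | intermediate
28 | B-alkyl-9-borabicyclo[3.3.1]nonane adduct of the allyl group of 27 (hydroxyl groups drawn free) | CC(C)=CCC/C(C)=C/CC/C(C)=C/CC[C@]1(CO)[C@@H](CCCB2C3CCCC2CCC3)/C(=C(/C)CO)CC[C@@]1(C)O | intermediate
29 | (1R,2R,3S,4Z)-2-(hydroxymethyl)-4-(1-hydroxypropan-2-ylidene)-3-(3-hydroxypropyl)-1-methyl-2-(homofarnesyl)cyclohexan-1-ol | CC(C)=CCC/C(C)=C/CC/C(C)=C/CC[C@]1(CO)[C@@H](CCCO)/C(=C(/C)CO)CC[C@@]1(C)O | intermediate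
30 | (2Z)-2-[(2S,3R,4R)-4-hydroxy-3-(hydroxymethyl)-2-(3-hydroxypropyl)-4-methyl-3-(homofarnesyl)cyclohexylidene]propanal | CC(C)=CCC/C(C)=C/CC/C(C)=C/CC[C@]1(CO)[C@@H](CCCO)/C(=C(/C)C=O)CC[C@@]1(C)O | target

**Step count and risks**

Total steps: 18. Longest linear sequence: 16 (steps 1–3 and 6–18, from farnesyl bromide); 15 from hexa-1,5-diyne.

Steps most likely to fail:

1. Step 14. The tertiary radical may be captured by a second trivalent-titanium centre before it closes the ring, which deoxygenates it back to the allylic alcohol, and facial discrimination at the quaternary carbon rests on a titanium chelate that may be weak. Fallback, setting out from 23 and returning at 25: the radical would be made without a metal reductant. The oxirane of 23 would be hydrolysed (HClO4 cat., THF/H2O, 0 °C) to the triol ethyl (2E,4Z)-5-methyl-6-(pivaloyloxy)-4-[(3R)-3,4,5-trihydroxy-3-methyl-4-(homofarnesyl)pentyl]hexa-2,4-dienoate F1. Its primary/tertiary 1,2-diol would be closed with 1,1'-thiocarbonyldiimidazole to the cyclic thionocarbonate ethyl (2E,4Z)-4-{(3R)-3-hydroxy-3-[4-(homofarnesyl)-2-sulfanylidene-1,3-dioxolan-4-yl]butyl}-5-methyl-6-(pivaloyloxy)hexa-2,4-dienoate F2. Bu3SnH/AIBN (slow addition, PhH, 80 °C) would then fragment F2 at the tertiary C–O bond (Barton–McCombie logic) to the same tertiary radical, long-lived at low stannane concentration, which should close 6-exo in a Giese addition. Hydrolysis of the primary O-stannyl thiolcarbonate gives 24, and acid lactonisation returns the route at 25.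

2. Step 6. C-Methylation of the chelated alkenylmagnesium by iodomethane may be too slow, so that protonation on work-up gives the trisubstituted alkene. Fallback, setting out from 10 and returning at 13: the same carbomagnesiation would be quenched with I2 to give the iodoalkene (2Z)-8-[(tert-butyldimethylsilyl)oxy]-3-iodo-2-(homofarnesyl)oct-2-en-6-yn-1-ol F3, and the methyl group would be introduced in a separate Negishi coupling (MeZnCl, Pd(PPh3)4, THF), which retains the alkene geometry and gives 13.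

3. Step 13. Oxidative addition and transmetalation at the tetrasubstituted iodoalkene may be slow, leaving room for protodeiodination, base-induced migration of the neighbouring oxirane or loss of the pivalate. Fallback, setting out from 17 and returning at 23: the acrylate would be built by carbonyl olefination and not by cross-coupling. The alkenylmagnesium from 17 (MeMgBr, CuI) would be formylated with DMF to the lactol 3-[(3R)-3-hydroxy-3-methyl-4-(homofarnesyl)pent-4-en-1-yl]-4-methyl-2,5-dihydrofuran-2-ol F4. A Wittig reaction with Ph3P=CHCO2Et (PhH, 60 °C) would open it to ethyl (2E,4Z)-6-hydroxy-4-[(3R)-3-hydroxy-3-methyl-4-(homofarnesyl)pent-4-en-1-yl]-5-methylhexa-2,4-dienoate F5. Pivaloylation as in step 11 would give ethyl (2E,4Z)-4-[(3R)-3-hydroxy-3-methyl-4-(homofarnesyl)pent-4-en-1-yl]-5-methyl-6-(pivaloyloxy)hexa-2,4-dienoate F6, and the vanadium-catalysed epoxidation of step 12 applied to F6 would give 23.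

Further compounds
F1 | step 14 | ethyl (2E,4Z)-5-methyl-6-(pivaloyloxy)-4-[(3R)-3,4,5-trihydroxy-3-methyl-4-(homofarnesyl)pentyl]hexa-2,4-dienoate | OCC(O)(CC/C=C(\C)CC/C=C(\C)CCC=C(C)C)[C@](C)(O)CC/C(=C(\C)COC(=O)C(C)(C)C)/C=C/C(=O)OCC
F2 | step 14 | ethyl (2E,4Z)-4-{(3R)-3-hydroxy-3-[4-(homofarnesyl)-2-sulfanylidene-1,3-dioxolan-4-yl]butyl}-5-methyl-6-(pivaloyloxy)hexa-2,4-dienoate | S=C1OCC(CC/C=C(\C)CC/C=C(\C)CCC=C(C)C)(O1)[C@](C)(O)CC/C(=C(\C)COC(=O)C(C)(C)C)/C=C/C(=O)OCC
F3 | step 6 | (2Z)-8-[(tert-butyldimethylsilyl)oxy]-3-iodo-2-(homofarnesyl)oct-2-en-6-yn-1-ol | OC/C(CC/C=C(\C)CC/C=C(\C)CCC=C(C)C)=C(\I)CCC#CCO[Si](C)(C)C(C)(C)C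
F4 | step 13 | 3-[(3R)-3-hydroxy-3-methyl-4-(homofarnesyl)pent-4-en-1-yl]-4-methyl-2,5-dihydrofuran-2-ol | C=C(CC/C=C(\C)CC/C=C(\C)CCC=C(C)C)[C@](C)(O)CCC1=C(C)COC1O
F5 | step 13 | ethyl (2E,4Z)-6-hydroxy-4-[(3R)-3-hydroxy-3-methyl-4-(homofarnesyl)pent-4-en-1-yl]-5-methylhexa-2,4-dienoate | C=C(CC/C=C(\C)CC/C=C(\C)CCC=C(C)C)[C@](C)(O)CC/C(=C(\C)CO)/C=C/C(=O)OCC
F6 | step 13 | ethyl (2E,4Z)-4-[(3R)-3-hydroxy-3-methyl-4-(homofarnesyl)pent-4-en-1-yl]-5-methyl-6-(pivaloyloxy)hexa-2,4-dienoate | C=C(CC/C=C(\C)CC/C=C(\C)CCC=C(C)C)[C@](C)(O)CC/C(=C(\C)COC(=O)C(C)(C)C)/C=C/C(=O)OCC
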